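The runs stem from a simulated flask from invented constants, and the scatter is random.

The ratio I watched was substrate charged to substrate left, and I took its logarithm, N, the count of e-foldings: where the rate goes in step with the substrate, N at fixed catalyst and time does not depend on the charge, and the fraction left is exp(−N).

| flask | substrate | precatalyst | remark | time |
|---|---|---|---|---|
| beta | 0.025 M | 30 µM | run made earlier |  |
| zeta | 0.025 M | 10 µM | run made earlier |  |
| Thursday's | 0.025 M | 20 µM |  | 1.0 h |
| Sunday's | 0.050 M | 20 µM |  | 1.0 h |
| Wednesday's | 0.10 M | 20 µM |  | 1.0 h |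
| Tuesday's | 0.20 M | 20 µM |  | 1.0 h |
| Monday's | 0.40 M | 20 µM |  | 1.0 h |

| run | time / min | target / % | substrate / % |
|---|---|---|---|
| beta | 1.00 | 0.8 | 99.5 |
| beta | 3.00 | 1.2 | 99.5 |
| beta | 6.00 | 4.4 | 95.3 |
| beta | 8.00 | 8.3 | 90.5 |
| beta | 12.0 | 17.7 | 82.7 |
| zeta | 1.00 | 0 | 99.7 |
| zeta | 2.00 | 0.5 | 100.1 |
| zeta | 3.00 | 0.2 | 99.7 |
| zeta | 6.00 | 0.8 | 98.5 |
| zeta | 12.0 | 6.0 | 93.6 |

(each reading ± 0.5 percentage points)

- [target] at the end for Thursday's, Sunday's, Wednesday's, Tuesday's, Monday's, in this order
- how the row runs (hardly changes / rises all the way / rises, then falls / falls, then rises / falls all the way)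

- "hardly changes" means that all values lie within two and a half points (for a concentration: within two and a half percent of the largest)

In the beta run N was 0.190 at 12.0 min and 0.0481 at 6.00 min, a ratio of 3.95 where a square law in time asks for 4. The zeta run, charged with 10 µM of precatalyst, gave 0.0661 at 12.0 min, so beta over zeta was 2.87 against a charge ratio of 3.00. Within the scatter of 0.5 percentage points, these readings went as precatalyst charged times time squared, which is how a slow start (induction period) reads when working catalyst grows steadily.

So I scaled the beta run to one number, H = 3.17, the e-foldings I reckoned for a flask charged with 0.025 M of substrate and 20 µM of precatalyst over 1.0 h. By that reckoning 4.22% of the substrate stays, so I put Thursday's at 0.0239 M.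

Was one number enough? For catalyst and time the readings bore it out as far as 12.0 min. For substrate the readings were silent, since both runs stood at 0.025 M, and Monday's charge is 16.0 times that. I committed to H anyway, which gave a row that kept rising, up to 0.383 M on Monday's.

The forecast gave 0.021 M for Thursday's and 0.0215 M for Monday's, with the shape hardly changes, the target “nearly independent of substrate”. We parted on Monday's, where my figure stood higher than its figure.

The flask gave 0.0241 M, 0.0476 M, 0.0900 M, 0.127 M and 0.0930 M: rises, then falls.

    substrate + enzyme → target + enzyme, rate k1*[substrate]*[enzyme]/(1 + ([substrate]/Km1) + ([substrate]/Ksi1)^2) (0.0917 M, 0.118 M, k = 225 L mol⁻¹ s⁻¹)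
    precatalyst → enzyme (k = 1.48 × 10⁻⁴ s⁻¹)

Thursday's left 3.49% of its substrate, which makes H read from that flask 3.36 against my 3.17. Monday's enzyme stood at 41.3% of the catalyst charged, level with Thursday's 41.3%, yet Monday's left 76.7% of its substrate, so N in Monday's flask was 0.265, lower than Thursday's by a factor of 12.7.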